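**The task.** As the chemist on these flasks, I had three runs in hand and a fourth to forecast.

| flask | starting material | reagent | time |
|---|---|---|---|
| violet | 0.250 M | 0.500 M |  |
| blue | 0.380 M | 0.500 M |  |
| amber | 0.250 M | 0.750 M |  |
| ochre | 0.250 M | 0.500 M | 13 min |

| violet run: time / min | violet run: [target] / M | blue run: time / min | blue run: [target] / M | amber run: time / min | amber run: [target] / M |
|---|---|---|---|---|---|
| 0.27 | 0.0033 | 0.27 | 0.0059 | 0.27 | 0.0041 |
| 0.42 | 0.0084 | 0.42 | 0.0120 | 0.42 | 0.0081 |
| 0.67 | 0.0159 | 0.67 | 0.0223 | 0.67 | 0.0145 |
| 1.1 | 0.0304 | 1.1 | 0.0471 | 1.1 | 0.0265 |
| 1.7 | 0.0509 | 1.7 | 0.0775 | 1.7 | 0.0427 |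
| 2.7 | 0.0832 | 2.7 | 0.1264 | 2.7 | 0.0672 |
| 4.2 | 0.1231 | 4.2 | 0.1869 | 4.2 | 0.0975 |
| 6.7 | 0.1707 | 6.7 | 0.2614 | 6.7 | 0.1411 |

(readings scatter by 8 × 10⁻⁴ M)

- Overall: starting material + reagent -> target.
- Constant volume, constant temperature.
- What is held in complexes is read along with the free species.
- "The second partner" is reagent.
- An order is taken over about fifteen percent of the charge, up and down.

- reaction order in [reagent] at the outset, round the charge of the violet run, defined at two percent of the starting material turned into target
- reaction order in [starting material] at the outset, round the charge of the violet run, defined at two percent of the starting material turned into target (one fixed amount of target, the same in the runs compared)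
- target in the ochre run at 13 min, as a share of the starting material charged

**Unmade charge.** A first-order rate constant can be turned round into a time: the span over which a stock halves, its half-life. I took as stock the unmade, meaning the starting material charged minus the target read, whatever form it was in. In the violet run the unmade fell from 0.127 M at 4.2 min to 0.0793 M at 6.7 min. That gave a halving time, the span in which the unmade halves, of 3.69 min. The pair of readings before gave 3.80 min, so I judged the late decay steady enough to count in halvings.

**My count.** The ochre flask had the violet charge, so I continued the violet run. From 6.7 min to 13 min lay 1.71 halvings. They left 9.70% of the ochre charge unmade, so I expected 90.3% as target.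

**The forecast.** It gave −0.3 for the reagent order, 0.85 for the starting-material order and 90% for the ochre share. It read both orders from the rates after a short lag, and it put the starting-material order slightly lower because at the asked conversion “the lag is not quite over”.

**The result.** The flask gave −0.025, 0.63 and 90.7%. The share agreed with the forecast, but the orders parted from it: the reagent order stood higher and the starting-material order lower.

    starting material ⇌ intermediate + by-product (0.5706 min⁻¹, 0.9060 M⁻¹ min⁻¹)
    intermediate + reagent → target (9.300 M⁻¹ min⁻¹)
    starting material + reagent ⇌ idle substrate-reagent adduct, settled at all times (5.770 M⁻¹)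
    2 starting material ⇌ idle substrate dimer, settled at all times (2.500 M⁻¹)

**The halving count.** The ochre run left 9.30% unmade, against my 9.70%. I then applied the count to the amber run, whose late readings gave a halving time of 5.15 min, longer than the violet 3.69 min. Counted from its 4.2 min reading, that put half of the amber charge made at 5.68 min, and the amber run reached it at 5.61 min. The main reason the ochre run fell short of full conversion at 13 min was starting material bound with reagent as idle substrate-reagent adduct: with that binding taken away, the share of target in the ochre run at that time rose from 90.7% to 99.7%.

(The numbers in the tables stem from a simulated flask for an exercise, noise included.)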